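In a one-step world, with J turning D into E and Q standing by, E stops at half of the D and Q together charged. Wednesday's flask stood at 52.2% by 15.0 min, higher than that, so Q was reaching E, and I credited Z with turning Q into D.

| setting | Wednesday's | Monday's | flask |
|---|---|---|---|
| D | 20 mM | 20 mM | 20 mM |
| Q | 20 mM | 20 mM | 20 mM |
| J | 2.2 equiv | 2.2 equiv | 2.20 equiv |
| Z | 0.1 mol% | 0.1 mol% | 0.1 mol% |
| temperature | 50 °C | 56 °C | 50 °C |
| remark | the very flask that is asked about, followed so far | run made earlier |  |
| time |  |  | 80 min |

- Wednesday's (time / min: E / %): 15.0: 52.2; 30.0: 58.9; 50.0: 62.5; 60.0: 62.9; 80.0: 63.7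
- Monday's (time / min: E / %): 15.0: 54.5; 30.0: 58.8; 50.0: 60.3; 60.0: 60.1; 80.0: 60.3

(readings scatter by 0.3 percentage points)

- J is single-handed; D and Q are mirror images of each other, charged as a racemate, each of them at the stated concentration
- what is taken out of E is counted as made
- additions bring no volume worth counting
- the handed part of J does not stay in what it makes, so the products of the two hands are mirror images too

- ochre: at 80 min add Z, 100% of the amount charged, then wait 2.5 h
- red: change nothing and wait 2.5 h more
- green: at 80 min raise the temperature by 20 K, then wait 2.5 h
- amber: at 80 min take out 90% of the E then present, then wait 2.5 h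
- grey: at 80 min add J, 50.0% of the amount charged, then wait 2.5 h

1. E, in percent of the D and Q together first charged, at 80 min
2. the option that brings most further E ("none" if no option brings more than 2 percentage points) (ochre / red / green / amber / grey / none)
3. E present, with what was taken out counted in, in percent of the D and Q together first charged, after red
4. E present, with what was taken out counted in, in percent of the D and Q together first charged, after green

Wednesday's flask flattened: its last rise, from 60.0 min to 80.0 min, was 0.8 percentage points, less than the 2 points that an option must beat. Yet the charge held 1.10 J per D and Q together, more than one. I therefore folded charge and reading into one number, 0.579, which I called φ, the J yield: moles of E made per mole of J charged. If J was the limiting reagent, φ was the share of J ending in E, and E would follow the J charged.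

I tested this on Monday's run, with the same charge at 56 °C. It gave φ = 0.548, and its last reading, 60.3%, lay lower than Wednesday's by more than the scatter of 0.3 points. So one number did not carry across temperature, and E alone could not tell a lack of J from a dying Z. I wagered on J: at Wednesday's φ, grey should bring 32 points, and the other options less than 2 points.

The forecast, unlike my wager, named ochre, with 63.5% now, 63.9% after red and 64.2% after green: “That pattern points to Z dying, and dying faster when hot.”

The flask gave 63.1%; grey was best, bringing 20 points, against 0.3 points for ochre, with 63.4% after red and 63.3% after green. In that flask J stood at 0.385% of its charge at 80.0 min.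

    J + D → E (k = 0.110 L mol⁻¹ s⁻¹, Ea = 57.0 kJ mol⁻¹)
    J → G (k = 1.50 × 10⁻⁴ s⁻¹, Ea = 98.0 kJ mol⁻¹)
    J + Q → X (k = 0.0170 L mol⁻¹ s⁻¹, Ea = 65.0 kJ mol⁻¹)
    2 J → L (k = 0.0160 L mol⁻¹ s⁻¹, Ea = 75.0 kJ mol⁻¹)
    D + Z ⇌ Q + Z, rate k5*[Z]*[D] forward; the back reaction follows from the equilibrium constant (k = 790 L mol⁻¹ s⁻¹, Ea = 46.0 kJ mol⁻¹)
    (constants at 50 °C)

The J added in grey returned φ = 0.356, less than Wednesday's. On a neighbouring flask, like this one but with 0.550 equiv of J, Wednesday's φ reckoned 15.9% of E. That flask gave 20.8%, a φ of 0.756, with J at 0% of its charge and Q at 38.0% of the D and Q together charged.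

The data are simulated from invented constants; scatter was added.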